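If a flask held little second catalyst, I counted the target standing in it per molecule of second catalyst charged.

| flask | substrate | solid reagent | free catalyst | second catalyst | remark | time |
|---|---|---|---|---|---|---|
| teal | 1 mM | 1.1 equiv | 0.05 mol% | 0.034 mol% | run made earlier |  |
| green | 1 mM | 1.1 equiv | 0.05 mol% | 1.2 mol% | run made earlier |  |
| autumn | 1.0 mM | 1.10 equiv | 0.05 mol% | 0.06 mol% |  | 2.0 min |
| summer | 1.0 mM | 1.10 equiv | 0.05 mol% | 0.2 mol% |  | 2.0 min |
| noon | 1.0 mM | 1.10 equiv | 0.05 mol% | 0.6 mol% |  | 2.0 min |
| dawn | 1.0 mM | 1.10 equiv | 0.05 mol% | 2 mol% |  | 2.0 min |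

| run | time / s | target / % | substrate / % |
|---|---|---|---|
| teal | 10.0 | 1.5 | 61.3 |
| teal | 15.0 | 2.2 | 58.3 |
| teal | 25.0 | 4.5 | 53.8 |
| teal | 40.0 | 5.1 | 48.5 |
| teal | 60.0 | 5.6 | 41.8 |
| teal | 80.0 | 5.9 | 35.8 |
| green | 12.0 | 30.6 | 38.2 |
| green | 25.0 | 42.9 | 10.2 |
| green | 40.0 | 46.2 | 2.4 |
| green | 50.0 | 45.7 | 1.1 |
| green | 60.0 | 46.2 | 0.4 |
| green | 80.0 | 46.2 | 0.2 |

(scatter of a reading: 0.3 percentage points)

- given per volume of solution although it is solid: solid reagent
- the numbers in the tables scatter by 0.3 percentage points (one standard deviation)
- at the start none of the solid reagent is in solution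
- "hardly changes" means that all values lie within two and a half points (for a concentration: within two and a half percent of the largest)

1. [target] at the end for autumn, summer, noon, dawn, in this order
2. how the row runs (falls, then rises / falls all the way / hardly changes / rises all the way / rises, then falls)

The two earlier runs did not seem to go together. Teal, with 0.034 mol% of second catalyst, stood at 5.9% target after 80.0 s, so its count was 174, the target standing per second catalyst charged. Green, with 1.2 mol%, reached 46.2% target on a count of 38.5, so the run with more target had the lower count.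

My reckoning cleared this up. Between 60.0 s and 80.0 s, teal lost 6 percentage points of substrate but gained 0.3 points of target, and 35.8% of substrate remained, so I took teal's count as a ceiling on target while substrate lasts. In green that ceiling was 2.09 mM, above the 1 mM of substrate charged, and substrate was down to 0.2%, so green ended without meeting it.

Carried forward, the count gave a ceiling on c(target) of 0.104 mM in autumn and 0.347 mM in summer. In noon it gave 1.04 mM, above the 1.0 mM charged, so I expected noon and dawn to end as green did.

The forecast gave 0.1 mM, 0.27 mM, 0.38 mM and 0.5 mM, a row that rises all the way, reading teal to mean that “the second catalyst seems to die after limited turnover”.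

The flasks gave 0.0965 mM, 0.238 mM, 0.395 mM and 0.496 mM, a row that rises all the way.

    solid reagent ⇌ partner, rate k1*(cs1 - [partner]) while solid is left; crystals form when [partner] > cs1 (solubility = 0.830 mM, k = 0.210 s⁻¹)
    partner + catalyst intermediate → second catalyst + target (k = 2.00 × 10⁵ M⁻¹ s⁻¹)
    partner → decomposition product (k = 2.30 × 10⁻⁴ s⁻¹)
    second catalyst + open intermediate ⇌ catalyst intermediate (K = 250 M⁻¹, k = 1.10 × 10⁵ M⁻¹ s⁻¹)
    substrate + target → side product (k = 110 M⁻¹ s⁻¹)
    substrate + free catalyst ⇌ free catalyst + open intermediate (K = 0.690, k = 2.10 × 10⁵ M⁻¹ s⁻¹)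

Counted as before, autumn's target came to 161 per second catalyst charged, against teal's 174, and dawn's to 24.8. In autumn at 2.00 min, second catalyst still stood at 98.1% of its charge, with 1.92% as catalyst intermediate, and 15.0% of the substrate remained. At that moment autumn's target, standing at 9.65% of the substrate charged, was being made at 0.952 times the rate of its removal.

(The earlier runs and the new flask come from a simulation from invented constants; scatter was added.)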